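## The problem

Target 24 is a (2S)-flavanone: ring A and the pyranone ring C share the C4a–C8a bond, and ring B (4-hydroxyphenyl) sits on C2, the only stereocentre. Ring A is hexasubstituted (O1 at C8a, prenyl at C8, OMe at C7, prenyl at C6, OH at C5, the C4 carbonyl at C4a). No electrophilic substitution can be trusted to find its site, so every group has to be placed by a regiospecific reaction. Nothing in the molecule can control C2, so it must come from a catalyst and then be kept. C2 is benzylic to an electron-rich ring and β to the ketone, so it is lost by retro-oxa-Michael ring opening under base once ring C is closed, and by β-elimination while the chain is still open. The prenyl double bonds exclude hydrogenolysis and strong electrophiles, and under strong acid the 6-prenyl group adds to the free 5-OH. The feature that makes the key step possible is that C4a carries an acyl carbon and C8a an oxygen on adjacent ring carbons, with a further oxygen at C5 on the other side of C4a. A carboxylate adding across a C4a≡C8a aryne polarised by a C5 alkoxy group delivers exactly this pattern. Before ring C closes, ring A is symmetric about the C4a···C7 axis, so a symmetric resorcinol can be carried far and either ortho oxygen may become O1.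

## Retrosynthesis

**24 from 23.** The two phenols are unmasked last from bis(methoxymethyl) ether 23. Acid-labile acetals are chosen because base opens the flavanone and hydrogenolysis would reduce the prenyl groups. The forward step needs acid mild enough to spare the 5-OH/6-prenyl pair.

**23 from 22 (cut O1–C2).** Ring C is closed by intramolecular Mitsunobu etherification of phenol-carbinol 22, with inversion from (3R) to (2S). A conjugate-addition closure would form the same bond without any control of C2. Cutting C8a–O1 instead would need a halide at the most crowded ring carbon. Precursor 22 is open-chain with one free phenol. The forward step must displace faster than it eliminates.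

**22 from 21, and 21 from 13 + 19 (cut C4a–C4 and C8a–O1).** Desilylation of 21 gives 22. Ketone 21 is cut at both bonds that join ring A to the C4–C3–C2 chain. In the forward sense aryne 20, released from ortho-silylaryl triflate 13 by CsF, inserts into the O–C(acyl) bond of acid 19.
- Friedel–Crafts, Hoesch or Fries acylation would need Lewis or Brønsted acid on a prenylated acetal-protected arene.
- An aryllithium route would put a basic, crowded nucleophile next to an enolisable β-silyloxy carbonyl.
- The aryne step runs under fluoride alone and makes the C–C and C–O bonds in one operation.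

This cut divides the molecule into two fragments of similar size, and 19 brings C4, C3 and the finished stereocentre. The forward step requires carboxylate attack at C8a rather than C4a, and acyl transfer rather than protonation.

**13 from 12, and 12 from 8 via 9–11 (cut C4a–Si).** Triflate 13 comes from phenol 12. The C–Si bond is made by bromine–lithium exchange on bis(silyl ether) 9 and a 1,3 O→C silyl shift to lithium phenoxide 10. This differentiates the two oxygens of symmetric diol 8 without a statistical step: 10 is capped as acetal 11 and the remaining O-silyl group is removed. The electron-rich arylsilane would protodesilylate in acid, so it is made only after the last acidic step of this branch.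

**8 from 7, 7 from 6, 6 from 5 (cut the two aryl–CH2 bonds).** The prenyl groups are simplified to allyl (cross-metathesis of 7 with 2-methyl-2-butene). The allyl groups come from double Claisen rearrangement of bis(allyl ether) 6, made from diol 5.
- Direct C-prenylation of 5 would compete with O-alkylation and over-alkylation.
- Lithiation–prenylation is excluded by the bromine and by the acidity of benzylic-allylic CH2 groups.
- With C2 of 5 blocked by bromine, the allyl groups can only end at the two carbons that flank the methoxy group.

**5 from 4, 4 from 2, 2 from 1 (cut C–Br).** Direct bromination of 1 should go para to a hydroxyl, the wrong carbon. The bromine is therefore placed by directed ortho-metalation of bis-acetal 2 between its two acetal oxygens (via 3), and 4 is then deprotected to 5.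

**19 from 18, 17, 16, 15 and 14.** The acid is reached by saponification of 18 and silylation of 17. The carbinol of 17 is set by asymmetric transfer hydrogenation of β-keto ester 16. Ester 16 is made by Claisen condensation of ketone 15 (from 14) with dimethyl carbonate, which forms the C3–C4 bond.

## Roads not taken

**Alternative 1:** Ring A would be built onto a finished ring C by cutting C4a–C5 and C8–C8a. In the forward sense, vinylketene acetal A3 would add to the C4a=C8a bond of bromo-dihydropyranone A2. Loss of HBr and methanol would aromatise the adduct to A1, the 4'-O-methoxymethyl ether of 24.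
- Merits: C2 of A2 could be set catalytically at the very start by asymmetric hetero-Diels–Alder chemistry. No activated benzylic carbinol is ever displaced. The 5-OH emerges free, and the diene encodes the whole substitution pattern of ring A.
- Weak points: A3 is a pentasubstituted diene whose reactive s-cis form is crowded and whose preparation needs a geometrically defined enol ether. A2 is a vinylogous ester and a poor dienophile. The heat and base needed for cycloaddition and HBr loss act on a β-aryloxy ketone that can racemise by ring opening once the 5-hydroxyflavanone exists.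
- Comparison: this road is more convergent and avoids both the inversion step and the exchange of one ring oxygen for another. The chosen plan sets against it that each of its steps has close precedent on crowded substrates. Its hot step also acts on a protected open-chain carbinol, where damage would show as a separable elimination product and not as erosion of enantiopurity.

**Alternative 2:** Ring A would be made from acyclic pieces by cutting C5–C6, C7–C8 and C4a–C5. Heating cyclobutenone A5 with ynol ether A6 would pass through ring opening, [2+2] addition, a second ring opening and 6π closure to give phenol A4.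
- Merits: one step gives the pentasubstituted phenol with unambiguous regiochemistry. For ring A alone it is probably shorter than the eight steps from 1 to 13 used here. A4 differs from 12 only by the silyl group, so it could feed the chosen route.
- Weak points: A6 is a labile alkoxyalkyne and A5 a multistep vinylogous ester. The strategy also leaves open how the C4–C3–C2 chain is attached at C4a of an acid-sensitive arene and how C2 is set, so a second strategic step is still needed.
- Comparison: alternative 2 is better on step economy for ring A. The chosen plan sets against it commercial starting materials, classical regiospecific steps, and a key step that solves the C-acylation as well.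

**Alternative 3:** Ring C would be closed at C8a–O1. CuI with 1,10-phenanthroline and Cs2CO3 would couple the C2 hydroxyl of bromo diol A8 with its C8a bromide to give flavan-4-ol A7. Oxidation at C4 and deprotection would follow.
- Merits: the C2–O bond of the carbinol is retained, so configuration is transferred without inversion, ionisation or elimination, and no enolisable ketone is present during closure. In stereochemical safety this closure is better than the Mitsunobu step chosen here.
- Weak points: A8 needs a ring A in which C8a bears bromine rather than oxygen, flanked by a prenyl group and the side chain. That pattern is harder to reach from phloroglucinol-type material, and copper-mediated etherification of such a crowded, electron-rich bromide with a secondary alkoxide is demanding. C4 must also be carried as an alcohol and re-oxidised.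
- Comparison: the chosen plan concedes the safer stereochemical course to alternative 3. It sets against it a metal-free bond formation at the crowded positions, no oxidation-state detour, and a ring A precursor from a symmetric resorcinol.

Key step: step 14

Remark: the target SMILES corresponds to the (2S)-flavanone, so a closure with inversion requires the (3R)-carbinol throughout.

## Route

Step 1
Reactants: 1 5-methoxybenzene-1,3-diol (5-methoxyresorcinol)
Product: 2 1-methoxy-3,5-bis(methoxymethoxy)benzene
Conditions: MOMCl, iPr2NEt, CH2Cl2, 0 °C → rt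
Reagents that add atoms: chloromethyl methyl ether, COCCl
Why: O-alkylation of both phenols (Williamson type); the acetal ethers are the directing groups for step 2.

Step 2
Reactants: 2 1-methoxy-3,5-bis(methoxymethoxy)benzene
Product: 4 2-bromo-5-methoxy-1,3-bis(methoxymethoxy)benzene, via 2-lithio arene 3 (not isolated)
Conditions: n-BuLi, THF, 0 °C; BrCCl2CCl2Br, −78 °C → rt
Reagents that add atoms: 1,2-dibromo-1,1,2,2-tetrachloroethane, BrC(Cl)(Cl)C(Cl)(Cl)Br
Why: Directed ortho-metalation; the carbon between the two acetal oxygens is the most acidic and doubly chelated, so lithiation should occur there rather than next to the methoxy group, and bromine transfer from the polyhaloethane gives the bromide that blocks this carbon in step 5 and serves as the lithium handle in step 7.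

Step 3
Reactants: 4 2-bromo-5-methoxy-1,3-bis(methoxymethoxy)benzene
Product: 5 2-bromo-5-methoxybenzene-1,3-diol
Conditions: HCl (2 M aq), MeOH, 40 °C
Reagents that add atoms: none
Why: Acid-catalysed acetal cleavage; nothing acid-sensitive is present yet.

Step 4
Reactants: 5 2-bromo-5-methoxybenzene-1,3-diol
Product: 6 2-bromo-5-methoxy-1,3-bis(prop-2-en-1-yloxy)benzene
Conditions: allyl bromide, K2CO3, acetone, reflux
Reagents that add atoms: allyl bromide, C=CCBr
Why: Williamson etherification of both phenols.

Step 5
Reactants: 6 2-bromo-5-methoxy-1,3-bis(prop-2-en-1-yloxy)benzene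
Product: 7 2-bromo-5-methoxy-4,6-di(prop-2-en-1-yl)benzene-1,3-diol
Conditions: PhNEt2, 190 °C
Reagents that add atoms: none
Why: Double aromatic Claisen rearrangement ([3,3]); bromine blocks the carbon between the oxygens, so each allyl group can settle only at a carbon flanking the methoxy group, and because allyl is symmetric end to end the direct ortho path and an ortho–para relay give the same product.

Step 6
Reactants: 7 2-bromo-5-methoxy-4,6-di(prop-2-en-1-yl)benzene-1,3-diol
Product: 8 2-bromo-5-methoxy-4,6-bis(3-methylbut-2-en-1-yl)benzene-1,3-diol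
Conditions: 2-methyl-2-butene (excess), RuCl2(=CHPh)(PCy3)(H2IMes) (second-generation Grubbs catalyst), CH2Cl2, 40 °C, sealed
Reagents that add atoms: 2-methyl-2-butene, CC=C(C)C
Why: Olefin cross-metathesis of both terminal allyl groups with excess trisubstituted alkene, the standard allyl-to-prenyl conversion; free phenols and the aryl bromide are tolerated.

Step 7
Reactants: 8 2-bromo-5-methoxy-4,6-bis(3-methylbut-2-en-1-yl)benzene-1,3-diol
Product: 12 3-methoxy-5-(methoxymethoxy)-2,4-bis(3-methylbut-2-en-1-yl)-6-(trimethylsilyl)phenol, via bis(trimethylsilyl) ether 9 (not isolated), via lithium phenoxide 10 (not isolated), via silyl ether 11 (not isolated)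
Conditions: HMDS, THF, 65 °C, evaporate; n-BuLi, THF, −78 → 0 °C; MOMCl, 0 °C → rt; K2CO3 (cat.), MeOH, 0 °C
Reagents that add atoms: hexamethyldisilazane, C[Si](C)(C)N[Si](C)(C)C; chloromethyl methyl ether, COCCl
Why: O-silylation, then bromine–lithium exchange followed at once by the 1,3 O→C silyl shift (retro-Brook rearrangement), which places silicon on carbon and frees exactly one of the two equivalent oxygens as its lithium salt; that oxygen is alkylated with MOMCl and the remaining aryl silyl ether is methanolysed, all under basic conditions that spare the acid-sensitive C–Si bond.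

Step 8
Reactants: 12 3-methoxy-5-(methoxymethoxy)-2,4-bis(3-methylbut-2-en-1-yl)-6-(trimethylsilyl)phenol
Product: 13 3-methoxy-5-(methoxymethoxy)-2,4-bis(3-methylbut-2-en-1-yl)-6-(trimethylsilyl)phenyl trifluoromethanesulfonate
Conditions: Tf2O, pyridine, CH2Cl2, −78 → 0 °C
Reagents that add atoms: trifluoromethanesulfonic anhydride, O=S(=O)(OS(=O)(=O)C(F)(F)F)C(F)(F)F
Why: O-sulfonylation of the hindered phenol; pyridine buffers the triflic acid so that the arylsilane and the acetal survive, and purification on amine-deactivated silica is planned for the same reason.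

Step 9
Reactants: 14 1-(4-hydroxyphenyl)ethan-1-one (4-hydroxyacetophenone)
Product: 15 1-[4-(methoxymethoxy)phenyl]ethan-1-one
Conditions: MOMCl, iPr2NEt, CH2Cl2, 0 °C → rt
Reagents that add atoms: chloromethyl methyl ether, COCCl
Why: O-alkylation of the phenol; the acetal matches the one on ring A so that both fall in the last step.

Step 10
Reactants: 15 1-[4-(methoxymethoxy)phenyl]ethan-1-one
Product: 16 methyl 3-[4-(methoxymethoxy)phenyl]-3-oxopropanoate
Conditions: NaH, (MeO)2CO, THF, reflux; AcOH quench
Reagents that add atoms: dimethyl carbonate, COC(=O)OC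
Why: Crossed Claisen condensation of the ketone enolate with dimethyl carbonate, driven by deprotonation of the β-keto ester.

Step 11
Reactants: 16 methyl 3-[4-(methoxymethoxy)phenyl]-3-oxopropanoate
Product: 17 methyl (3R)-3-hydroxy-3-[4-(methoxymethoxy)phenyl]propanoate
Conditions: RuCl[(R,R)-TsDPEN](p-cymene) (cat.), HCO2H–Et3N (5:2), EtOAc, 40 °C
Reagents that add atoms: none
Why: Noyori-type asymmetric transfer hydrogenation of an aryl ketone; the (R,R)-ligand should deliver hydride to the face that gives the (R)-carbinol, by analogy with acetophenone-type substrates, and the buffered medium spares the acetal.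

Step 12
Reactants: 17 methyl (3R)-3-hydroxy-3-[4-(methoxymethoxy)phenyl]propanoate
Product: 18 methyl (3R)-3-[4-(methoxymethoxy)phenyl]-3-[(triisopropylsilyl)oxy]propanoate
Conditions: TIPSOTf (slight excess), 2,6-lutidine, CH2Cl2, −78 → 0 °C
Reagents that add atoms: triisopropylsilyl trifluoromethanesulfonate, CC(C)[Si](OS(=O)(=O)C(F)(F)F)(C(C)C)C(C)C
Why: O-silylation of the secondary alcohol; the bulky silyl ether is chosen because it resists fluoride and is a poor leaving group in step 14, and low temperature with little excess keeps the silyl triflate from attacking the aryl acetal.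

Step 13
Reactants: 18 methyl (3R)-3-[4-(methoxymethoxy)phenyl]-3-[(triisopropylsilyl)oxy]propanoate
Product: 19 (3R)-3-[4-(methoxymethoxy)phenyl]-3-[(triisopropylsilyl)oxy]propanoic acid
Conditions: LiOH, THF–MeOH–H2O, rt; 1 M HCl to pH 4, 0 °C
Reagents that add atoms: lithium hydroxide, [Li+].[OH-]
Why: Ester saponification at room temperature, where β-elimination of the silyloxy group should not compete; brief, cold acidification spares the acetal.

Step 14
Reactants: 13 3-methoxy-5-(methoxymethoxy)-2,4-bis(3-methylbut-2-en-1-yl)-6-(trimethylsilyl)phenyl trifluoromethanesulfonate; 19 (3R)-3-[4-(methoxymethoxy)phenyl]-3-[(triisopropylsilyl)oxy]propanoic acid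
Product: 21 (3R)-1-[2-hydroxy-4-methoxy-6-(methoxymethoxy)-3,5-bis(3-methylbut-2-en-1-yl)phenyl]-3-[4-(methoxymethoxy)phenyl]-3-[(triisopropylsilyl)oxy]propan-1-one, via aryne 20 (not isolated)
Conditions: CsF, THF, 125 °C, sealed tube (13 in slight excess)
Reagents that add atoms: none
Why: Fluoride attacks silicon and triflate leaves, giving aryne 20 with the triple bond between C4a and C8a. The C5 acetal oxygen withdraws inductively and distorts the aryne so that C8a is the more electrophilic end; the caesium carboxylate of 19 should therefore add at C8a and leave the aryl anion at C4a beside the stabilising oxygen, a bias that has to outweigh the steric pressure of the C8 prenyl group. The C4a anion then attacks the carbonyl of the aryl ester just formed, through a four-membered alkoxide that opens to the phenoxide, so the aryne is inserted into the O–C(acyl) bond and the C8a–O1 and C4a–C4 bonds are made together. The closest known reaction type is the fluoride-induced C–O insertion of arynes into carboxylic acids, which gives ortho-hydroxyaryl ketones in hot THF; in this aprotic medium acyl transfer should prevail over protonation to the O-aryl ester. No ring persists, since the four-membered intermediate is transient, and no stereocentre is formed. The (R)-carbinol is β to the new ketone and cannot epimerise; it could be lost only by elimination of silyloxide, which the bulky triisopropylsilyl ether is chosen to resist. The acetals and prenyl groups are inert to CsF, and only a small excess of 13 is used so that the hindered product phenoxide is not arylated again.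

Step 15
Reactants: 21 (3R)-1-[2-hydroxy-4-methoxy-6-(methoxymethoxy)-3,5-bis(3-methylbut-2-en-1-yl)phenyl]-3-[4-(methoxymethoxy)phenyl]-3-[(triisopropylsilyl)oxy]propan-1-one
Product: 22 (3R)-3-hydroxy-1-[2-hydroxy-4-methoxy-6-(methoxymethoxy)-3,5-bis(3-methylbut-2-en-1-yl)phenyl]-3-[4-(methoxymethoxy)phenyl]propan-1-one
Conditions: HF·pyridine, pyridine, THF, 0 °C → rt
Reagents that add atoms: none
Why: Fluoride-mediated Si–O cleavage under buffered, non-basic conditions, so that the β-hydroxy ketone neither eliminates nor undergoes retro-aldol cleavage; aryl acetals tolerate pyridine-buffered HF.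

Step 16
Reactants: 22 (3R)-3-hydroxy-1-[2-hydroxy-4-methoxy-6-(methoxymethoxy)-3,5-bis(3-methylbut-2-en-1-yl)phenyl]-3-[4-(methoxymethoxy)phenyl]propan-1-one
Product: 23 (2S)-7-methoxy-5-(methoxymethoxy)-2-[4-(methoxymethoxy)phenyl]-6,8-bis(3-methylbut-2-en-1-yl)-2,3-dihydro-4H-chromen-4-one
Conditions: PPh3, DIAD, THF, 0 °C
Reagents that add atoms: none
Why: Intramolecular Mitsunobu etherification; the only free phenol displaces the activated benzylic carbinol in a six-membered closure with inversion, turning (3R) into (2S), and the low temperature is meant to keep this closure ahead of elimination or ionisation.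

Step 17
Reactants: 23 (2S)-7-methoxy-5-(methoxymethoxy)-2-[4-(methoxymethoxy)phenyl]-6,8-bis(3-methylbut-2-en-1-yl)-2,3-dihydro-4H-chromen-4-one
Product: 24 (2S)-5-hydroxy-2-(4-hydroxyphenyl)-7-methoxy-6,8-bis(3-methylbut-2-en-1-yl)-2,3-dihydro-4H-chromen-4-one
Conditions: HCl (3 M aq), MeOH, 40 °C, short reaction time
Reagents that add atoms: none
Why: Acid-catalysed cleavage of both aryl acetals, the one peri to the carbonyl being assisted by chelation; flavanones hold their C2 configuration under mild acid, and time and temperature are limited so that the 6-prenyl group does not add to the new 5-OH.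

## Compound list

1 | 5-methoxybenzene-1,3-diol (5-methoxyresorcinol) | COc1cc(O)cc(O)c1 | starting material
2 | 1-methoxy-3,5-bis(methoxymethoxy)benzene | COCOc1cc(OC)cc(OCOC)c1 | intermediate
3 | [4-methoxy-2,6-bis(methoxymethoxy)phenyl]lithium (not isolated) | [Li]c1c(OCOC)cc(OC)cc1OCOC | intermediate
4 | 2-bromo-5-methoxy-1,3-bis(methoxymethoxy)benzene | COCOc1cc(OC)cc(OCOC)c1Br | intermediate
5 | 2-bromo-5-methoxybenzene-1,3-diol | COc1cc(O)c(Br)c(O)c1 | intermediate
6 | 2-bromo-5-methoxy-1,3-bis(prop-2-en-1-yloxy)benzene | C=CCOc1cc(OC)cc(OCC=C)c1Br | intermediate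
7 | 2-bromo-5-methoxy-4,6-di(prop-2-en-1-yl)benzene-1,3-diol | COc1c(CC=C)c(O)c(Br)c(O)c1CC=C | intermediate
8 | 2-bromo-5-methoxy-4,6-bis(3-methylbut-2-en-1-yl)benzene-1,3-diol | COc1c(CC=C(C)C)c(O)c(Br)c(O)c1CC=C(C)C | intermediate
9 | 2-bromo-5-methoxy-4,6-bis(3-methylbut-2-en-1-yl)-1,3-bis(trimethylsilyloxy)benzene (not isolated) | COc1c(CC=C(C)C)c(O[Si](C)(C)C)c(Br)c(O[Si](C)(C)C)c1CC=C(C)C | intermediate
10 | lithium 3-methoxy-2,4-bis(3-methylbut-2-en-1-yl)-6-(trimethylsilyl)-5-(trimethylsilyloxy)phenolate (not isolated) | [Li+].[O-]c1c(CC=C(C)C)c(OC)c(CC=C(C)C)c(O[Si](C)(C)C)c1[Si](C)(C)C | intermediate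
11 | [3-methoxy-5-(methoxymethoxy)-2,4-bis(3-methylbut-2-en-1-yl)-6-(trimethylsilyl)phenoxy]trimethylsilane (not isolated) | COc1c(CC=C(C)C)c(O[Si](C)(C)C)c([Si](C)(C)C)c(OCOC)c1CC=C(C)C | intermediate
12 | 3-methoxy-5-(methoxymethoxy)-2,4-bis(3-methylbut-2-en-1-yl)-6-(trimethylsilyl)phenol | COc1c(CC=C(C)C)c(O)c([Si](C)(C)C)c(OCOC)c1CC=C(C)C | intermediate
13 | 3-methoxy-5-(methoxymethoxy)-2,4-bis(3-methylbut-2-en-1-yl)-6-(trimethylsilyl)phenyl trifluoromethanesulfonate | COc1c(CC=C(C)C)c(OCOC)c([Si](C)(C)C)c(OS(=O)(=O)C(F)(F)F)c1CC=C(C)C | intermediate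
14 | 1-(4-hydroxyphenyl)ethan-1-one (4-hydroxyacetophenone) | CC(=O)c1ccc(O)cc1 | starting material
15 | 1-[4-(methoxymethoxy)phenyl]ethan-1-one | CC(=O)c1ccc(OCOC)cc1 | intermediate
16 | methyl 3-[4-(methoxymethoxy)phenyl]-3-oxopropanoate | COC(=O)CC(=O)c1ccc(OCOC)cc1 | intermediate
17 | methyl (3R)-3-hydroxy-3-[4-(methoxymethoxy)phenyl]propanoate | COC(=O)C[C@@H](O)c1ccc(OCOC)cc1 | intermediate
18 | methyl (3R)-3-[4-(methoxymethoxy)phenyl]-3-[(triisopropylsilyl)oxy]propanoate | COC(=O)C[C@@H](O[Si](C(C)C)(C(C)C)C(C)C)c1ccc(OCOC)cc1 | intermediate
19 | (3R)-3-[4-(methoxymethoxy)phenyl]-3-[(triisopropylsilyl)oxy]propanoic acid | OC(=O)C[C@@H](O[Si](C(C)C)(C(C)C)C(C)C)c1ccc(OCOC)cc1 | intermediate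
20 | 1,2-didehydro-4-methoxy-6-(methoxymethoxy)-3,5-bis(3-methylbut-2-en-1-yl)benzene, the aryne (not isolated) | COC1=C(CC=C(C)C)C#CC(OCOC)=C1CC=C(C)C | intermediate
21 | (3R)-1-[2-hydroxy-4-methoxy-6-(methoxymethoxy)-3,5-bis(3-methylbut-2-en-1-yl)phenyl]-3-[4-(methoxymethoxy)phenyl]-3-[(triisopropylsilyl)oxy]propan-1-one | COc1c(CC=C(C)C)c(OCOC)c(c(O)c1CC=C(C)C)C(=O)C[C@@H](O[Si](C(C)C)(C(C)C)C(C)C)c1ccc(OCOC)cc1 | intermediate
22 | (3R)-3-hydroxy-1-[2-hydroxy-4-methoxy-6-(methoxymethoxy)-3,5-bis(3-methylbut-2-en-1-yl)phenyl]-3-[4-(methoxymethoxy)phenyl]propan-1-one | COc1c(CC=C(C)C)c(OCOC)c(c(O)c1CC=C(C)C)C(=O)C[C@@H](O)c1ccc(OCOC)cc1 | intermediate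
23 | (2S)-7-methoxy-5-(methoxymethoxy)-2-[4-(methoxymethoxy)phenyl]-6,8-bis(3-methylbut-2-en-1-yl)-2,3-dihydro-4H-chromen-4-one | COc1c(CC=C(C)C)c(OCOC)c2c(c1CC=C(C)C)O[C@H](c1ccc(OCOC)cc1)CC2=O | intermediate
24 | (2S)-5-hydroxy-2-(4-hydroxyphenyl)-7-methoxy-6,8-bis(3-methylbut-2-en-1-yl)-2,3-dihydro-4H-chromen-4-one | COc1c(CC=C(C)C)c(O)c2c(c1CC=C(C)C)O[C@H](c1ccc(O)cc1)CC2=O | target

## Step count and least certain steps

Total: 17 steps. Longest linear sequence: 12 steps (steps 1–8 and 14–17, from 1). The acid branch (steps 9–13) has 5 steps.

**Step 14 (key step).**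
- What may go wrong: protonation of the aryl anion before acyl transfer, which stops the sequence at O-arylation; carboxylate attack at C4a instead of C8a because the C8 prenyl group crowds the electronically preferred site; loss of silyloxide by β-elimination at the temperature needed; ene-type consumption of the aryne by prenyl double bonds.
- First adjustment: a soluble fluoride source at lower temperature.
- Fallback: it changes the approach to an aryllithium acylation, sets out from 8 and 19 and returns at 21. Diol 8 is converted with NaH and MOMCl into 2-bromo-5-methoxy-1,3-bis(methoxymethoxy)-4,6-bis(3-methylbut-2-en-1-yl)benzene F1. Bromine–lithium exchange with n-BuLi at −78 °C gives [4-methoxy-2,6-bis(methoxymethoxy)-3,5-bis(3-methylbut-2-en-1-yl)phenyl]lithium F2. Acid 19 is coupled with N,O-dimethylhydroxylamine hydrochloride and a carbodiimide to (3R)-N-methoxy-N-methyl-3-[4-(methoxymethoxy)phenyl]-3-[(triisopropylsilyl)oxy]propanamide F3. Addition of F2 to F3 gives (3R)-1-[4-methoxy-2,6-bis(methoxymethoxy)-3,5-bis(3-methylbut-2-en-1-yl)phenyl]-3-[4-(methoxymethoxy)phenyl]-3-[(triisopropylsilyl)oxy]propan-1-one F4. Its two ortho acetals are equivalent, so brief treatment with dilute HCl in MeOH, in which the carbonyl assists loss of the first acetal and the resulting hydrogen bond slows loss of the second, gives 21.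

**Step 7.**
- What may go wrong: sluggish O-alkylation of the crowded lithium phenoxide; transfer of silyl groups between oxygens; attack of n-BuLi at silicon instead of bromine; protodesilylation during work-up.
- Fallback: it differentiates the oxygens before the silyl shift, sets out from 8 and returns at 12. Mono-alkylation of 8 with one equivalent of NaH and MOMCl, a statistical step with recycling of 8, gives 2-bromo-5-methoxy-3-(methoxymethoxy)-4,6-bis(3-methylbut-2-en-1-yl)phenol F5. Silylation with HMDS gives [2-bromo-5-methoxy-3-(methoxymethoxy)-4,6-bis(3-methylbut-2-en-1-yl)phenoxy]trimethylsilane F6. Treatment with n-BuLi at −78 °C effects exchange and retro-Brook shift, and aqueous work-up delivers 12.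

**Step 16.**
- What may go wrong: elimination of the activated carbinol to the enone, or partial ionisation at the alkoxy-substituted benzylic carbon, either of which costs material or enantiopurity.
- Fallback: it gives up stereospecific closure for a kinetic resolution, sets out from 22 and returns at 23. Treatment of 22 with MsCl and Et3N gives (2E)-1-[2-hydroxy-4-methoxy-6-(methoxymethoxy)-3,5-bis(3-methylbut-2-en-1-yl)phenyl]-3-[4-(methoxymethoxy)phenyl]prop-2-en-1-one F7. NaOAc in hot ethanol cyclises it by oxa-Michael addition to racemic 7-methoxy-5-(methoxymethoxy)-2-[4-(methoxymethoxy)phenyl]-6,8-bis(3-methylbut-2-en-1-yl)-2,3-dihydro-4H-chromen-4-one F8. Asymmetric transfer hydrogenation with RuCl[(R,R)-TsDPEN](p-cymene) and HCO2H–Et3N is stopped near half conversion. By the usual sense of induction it should reduce the (2R)-ketone to (2R,4R)-7-methoxy-5-(methoxymethoxy)-2-[4-(methoxymethoxy)phenyl]-6,8-bis(3-methylbut-2-en-1-yl)-3,4-dihydro-2H-chromen-4-ol F9 and leave 23, which is separated.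

**Step 17.**
- What may go wrong: acid-catalysed addition of the freed 5-OH to the 6-prenyl double bond (chroman formation), or slow ring opening of the flavanone on long exposure to acid.
- Fallback: it replaces protic hydrolysis by silyl transfer, sets out from 23 and returns at 24. TMSOTf with 2,2'-bipyridyl in CH2Cl2 at 0 °C converts both aryl acetals into silyl ethers, giving (2S)-7-methoxy-6,8-bis(3-methylbut-2-en-1-yl)-5-(trimethylsilyloxy)-2-[4-(trimethylsilyloxy)phenyl]-2,3-dihydro-4H-chromen-4-one F10. Addition of water at neutral pH hydrolyses it to 24.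

## Further compounds

F1 | step 14 | 2-bromo-5-methoxy-1,3-bis(methoxymethoxy)-4,6-bis(3-methylbut-2-en-1-yl)benzene | COc1c(CC=C(C)C)c(OCOC)c(Br)c(OCOC)c1CC=C(C)C
F2 | step 14 | [4-methoxy-2,6-bis(methoxymethoxy)-3,5-bis(3-methylbut-2-en-1-yl)phenyl]lithium | [Li]c1c(OCOC)c(CC=C(C)C)c(OC)c(CC=C(C)C)c1OCOC
F3 | step 14 | (3R)-N-methoxy-N-methyl-3-[4-(methoxymethoxy)phenyl]-3-[(triisopropylsilyl)oxy]propanamide | CON(C)C(=O)C[C@@H](O[Si](C(C)C)(C(C)C)C(C)C)c1ccc(OCOC)cc1
F4 | step 14 | (3R)-1-[4-methoxy-2,6-bis(methoxymethoxy)-3,5-bis(3-methylbut-2-en-1-yl)phenyl]-3-[4-(methoxymethoxy)phenyl]-3-[(triisopropylsilyl)oxy]propan-1-one | COc1c(CC=C(C)C)c(OCOC)c(c(OCOC)c1CC=C(C)C)C(=O)C[C@@H](O[Si](C(C)C)(C(C)C)C(C)C)c1ccc(OCOC)cc1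
F5 | step 7 | 2-bromo-5-methoxy-3-(methoxymethoxy)-4,6-bis(3-methylbut-2-en-1-yl)phenol | COc1c(CC=C(C)C)c(O)c(Br)c(OCOC)c1CC=C(C)C
F6 | step 7 | [2-bromo-5-methoxy-3-(methoxymethoxy)-4,6-bis(3-methylbut-2-en-1-yl)phenoxy]trimethylsilane | COc1c(CC=C(C)C)c(O[Si](C)(C)C)c(Br)c(OCOC)c1CC=C(C)C
F7 | step 16 | (2E)-1-[2-hydroxy-4-methoxy-6-(methoxymethoxy)-3,5-bis(3-methylbut-2-en-1-yl)phenyl]-3-[4-(methoxymethoxy)phenyl]prop-2-en-1-one | COc1c(CC=C(C)C)c(OCOC)c(c(O)c1CC=C(C)C)C(=O)/C=C/c1ccc(OCOC)cc1
F8 | step 16 | racemic 7-methoxy-5-(methoxymethoxy)-2-[4-(methoxymethoxy)phenyl]-6,8-bis(3-methylbut-2-en-1-yl)-2,3-dihydro-4H-chromen-4-one | COc1c(CC=C(C)C)c(OCOC)c2c(c1CC=C(C)C)OC(c1ccc(OCOC)cc1)CC2=O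
F9 | step 16 | (2R,4R)-7-methoxy-5-(methoxymethoxy)-2-[4-(methoxymethoxy)phenyl]-6,8-bis(3-methylbut-2-en-1-yl)-3,4-dihydro-2H-chromen-4-ol | COc1c(CC=C(C)C)c(OCOC)c2c(c1CC=C(C)C)O[C@@H](c1ccc(OCOC)cc1)C[C@H]2O
F10 | step 17 | (2S)-7-methoxy-6,8-bis(3-methylbut-2-en-1-yl)-5-(trimethylsilyloxy)-2-[4-(trimethylsilyloxy)phenyl]-2,3-dihydro-4H-chromen-4-one | COc1c(CC=C(C)C)c(O[Si](C)(C)C)c2c(c1CC=C(C)C)O[C@H](c1ccc(O[Si](C)(C)C)cc1)CC2=O
A1 | alternative 1 | (2S)-5-hydroxy-7-methoxy-2-[4-(methoxymethoxy)phenyl]-6,8-bis(3-methylbut-2-en-1-yl)-2,3-dihydro-4H-chromen-4-one | COc1c(CC=C(C)C)c(O)c2c(c1CC=C(C)C)O[C@H](c1ccc(OCOC)cc1)CC2=O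
A2 | alternative 1 | (2S)-5-bromo-2-[4-(methoxymethoxy)phenyl]-2,3-dihydro-4H-pyran-4-one | BrC1=CO[C@H](c2ccc(OCOC)cc2)CC1=O
A3 | alternative 1 | {[1,3-dimethoxy-7-methyl-2-(3-methylbut-2-en-1-yl)octa-1,3,6-trien-1-yl]oxy}trimethylsilane | COC(O[Si](C)(C)C)=C(CC=C(C)C)C(OC)=CCC=C(C)C
A4 | alternative 2 | 3-methoxy-5-(methoxymethoxy)-2,4-bis(3-methylbut-2-en-1-yl)phenol | COc1c(CC=C(C)C)c(O)cc(OCOC)c1CC=C(C)C
A5 | alternative 2 | 3-(methoxymethoxy)-2-(3-methylbut-2-en-1-yl)cyclobut-2-en-1-one | O=C1CC(OCOC)=C1CC=C(C)C
A6 | alternative 2 | 1-methoxy-5-methylhex-4-en-1-yne | COC#CCC=C(C)C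
A7 | alternative 3 | (2S,4R)-7-methoxy-5-(methoxymethoxy)-2-[4-(methoxymethoxy)phenyl]-6,8-bis(3-methylbut-2-en-1-yl)-3,4-dihydro-2H-chromen-4-ol | COc1c(CC=C(C)C)c(OCOC)c2c(c1CC=C(C)C)O[C@H](c1ccc(OCOC)cc1)C[C@H]2O
A8 | alternative 3 | (1R,3S)-1-[2-bromo-4-methoxy-6-(methoxymethoxy)-3,5-bis(3-methylbut-2-en-1-yl)phenyl]-3-[4-(methoxymethoxy)phenyl]propane-1,3-diol | COc1c(CC=C(C)C)c(OCOC)c(c(Br)c1CC=C(C)C)[C@H](O)C[C@H](O)c1ccc(OCOC)cc1
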